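**Plan**
- Retrosynthesis: the seven methoxymethyl (MOM) ethers come off last. Ring C of the flavanone is then cut at C2–C3 and O1–C8a, giving an o-fluoroaryl methyl ketone and 2,4-bis(methoxymethoxy)benzaldehyde. The cyclohexene is cut by retro-Diels–Alder into a 2'-hydroxychalcone and an (E)-1-aryl-myrcene, and these are cut at the aryl–vinyl bond (Heck) and at chalcone Cα=Cβ (Claisen–Schmidt).
- Enabling feature: in ring C the unit C3–C4(=O)–C4a=C8a–O1 is a vinylogous ester. C8a lies ortho to the C4 carbonyl and meta to both ring-A oxygens (C5, C7), so a fluoride at C8a is displaceable by an alkoxide, and C3 is the methyl of an aryl methyl ketone that can add to an aldehyde.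
- Forward order: ring A (5-fluororesorcinol → acetyl, iodide, MOM) → Heck with myrcene → diene; chalcone by C-prenylation, MOM protection and Claisen–Schmidt; Diels–Alder builds the cyclohexene; enol silane; aldol/SNAr annulation closes ring C; deprotection.
- Stereochemistry: the all-trans cyclohexene centres (1R,5S,6R) come from an exo-selective Diels–Alder of the E-chalcone under a chiral borate. Flavanone C2 (S) comes from a catalyst-controlled Mukaiyama aldol and is untouched by the ring closure.

Key step: step 11

Assumption: the (S)-VANOL borate (step 9) and the (R)-tryptophan-derived oxazaborolidinone (step 11) are taken to have the facial preferences needed here; if either proves opposite, its mirror-image ligand is used with no other change.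

Step 1
Reactants: 1 5-fluororesorcinol
Product: 2 1-(2-fluoro-4,6-dihydroxyphenyl)ethan-1-one
Conditions: AcOH, ZnCl2, 140 °C
Reagents that add atoms: acetic acid, CC(=O)O
Why: Nencki C-acylation of a resorcinol should occur para to one hydroxyl and ortho to the other (next to the small fluorine), as with other 5-substituted resorcinols, and not between the two hydroxyls.

Step 2
Reactants: 2 1-(2-fluoro-4,6-dihydroxyphenyl)ethan-1-one
Product: 3 1-(6-fluoro-2,4-dihydroxy-3-iodophenyl)ethan-1-one
Conditions: I2, HIO3, EtOH–H2O, 25 °C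
Reagents that add atoms: iodine, [I][I]; iodic acid, O[I](=O)=O
Why: Electrophilic aromatic iodination should take the doubly activated carbon between the two hydroxyls (para to fluorine), the known preference of 2,4-dihydroxyacetophenones under iodine/iodic acid.

Step 3
Reactants: 3 1-(6-fluoro-2,4-dihydroxy-3-iodophenyl)ethan-1-one
Product: 4 1-[6-fluoro-3-iodo-2,4-bis(methoxymethoxy)phenyl]ethan-1-one
Conditions: NaH, MOMCl, DMF, 0 → 25 °C
Reagents that add atoms: chloromethyl methyl ether, COCCl
Why: Williamson-type O-alkylation of both phenoxides (the chelated one needs the sodium salt in DMF) gives base-stable ethers that do not interfere with the later arylpalladium, Lewis acid or fluoride steps.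

Step 4
Reactants: 4 1-[6-fluoro-3-iodo-2,4-bis(methoxymethoxy)phenyl]ethan-1-one; 5 myrcene
Product: 6 1-[6-fluoro-2,4-bis(methoxymethoxy)-3-[(1E)-7-methyl-3-methylideneocta-1,6-dien-1-yl]phenyl]ethan-1-one
Conditions: Pd(OAc)2 (cat.), P(o-tol)3, n-Bu4NCl, K2CO3, DMF, 80 °C, excess 5
Reagents that add atoms: none
Why: Mizoroki–Heck arylation of a 1,3-diene: the arylpalladium should add to the unsubstituted vinyl CH2 of myrcene, and the resulting π-allylpalladium should lose a benzylic hydrogen to give the conjugated (E)-1-aryl diene, the other two alkenes of myrcene being less reactive.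

Step 5
Reactants: 7 2,4-dihydroxybenzaldehyde
Product: 8 2,4-bis(methoxymethoxy)benzaldehyde
Conditions: NaH, MOMCl, DMF, 0 → 25 °C
Reagents that add atoms: chloromethyl methyl ether, COCCl
Why: Williamson-type O-alkylation of both phenoxides; the product serves twice, in step 8 and in step 11.

Step 6
Reactants: 9 1-(2,4-dihydroxyphenyl)ethan-1-one; 10 prenyl bromide
Product: 11 1-[2,4-dihydroxy-3-(3-methylbut-2-en-1-yl)phenyl]ethan-1-one
Conditions: 10 % aq. KOH, 0 → 25 °C
Reagents that add atoms: none
Why: C-alkylation of the ambident resorcinolate in water, where solvation of oxygen steers the allylic bromide to carbon, should favour the doubly activated C3 between the two oxygens; O-alkyl and C5 isomers are removed by chromatography.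

Step 7
Reactants: 11 1-[2,4-dihydroxy-3-(3-methylbut-2-en-1-yl)phenyl]ethan-1-one
Product: 12 1-[2-hydroxy-4-(methoxymethoxy)-3-(3-methylbut-2-en-1-yl)phenyl]ethan-1-one
Conditions: MOMCl, K2CO3, acetone, 25 °C
Reagents that add atoms: chloromethyl methyl ether, COCCl
Why: Selective Williamson etherification: with the weak base only the free 4-OH reacts, while the 2-OH, hydrogen-bonded to the ketone, stays free as the later binding site for boron.

Step 8
Reactants: 12 1-[2-hydroxy-4-(methoxymethoxy)-3-(3-methylbut-2-en-1-yl)phenyl]ethan-1-one; 8 2,4-bis(methoxymethoxy)benzaldehyde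
Product: 13 (2E)-3-[2,4-bis(methoxymethoxy)phenyl]-1-[2-hydroxy-4-(methoxymethoxy)-3-(3-methylbut-2-en-1-yl)phenyl]prop-2-en-1-one
Conditions: KOH, EtOH–H2O, 25 °C
Reagents that add atoms: none
Why: Claisen–Schmidt condensation (aldol addition, then E1cB dehydration) should give the E-enone, and MOM ethers and the prenyl group are inert to hydroxide.

Step 9
Reactants: 13 the 2'-hydroxychalcone; 6 the aryl-myrcene diene
Product: 14 all-trans (1R,5S,6R) cyclohexene adduct
Conditions: chiral borate pre-formed from (S)-VANOL, BH3·THF and AcOH (30 mol %), 5 Å molecular sieves, PhCF3, 25 °C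
Reagents that add atoms: none
Why: Diels–Alder reaction of a 2'-hydroxychalcone chelated to a chiral boron Lewis acid: the diene CH2 terminus bonds to the chalcone β-carbon, the E-alkene fixes acyl and aryl trans at C6/C5, the exo transition state (the bulky borate-bound acyl group away from the di-ortho-substituted aryl of the diene) should place the ring-A aryl trans to the acyl at C1/C6, and the VANOL ligand shields one face to set the absolute configuration of all three centres.

Step 10
Reactants: 14 all-trans (1R,5S,6R) cyclohexene adduct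
Product: 15 trimethylsilyl enol ether of the methyl ketone (benzoyl 2-OH also silylated)
Conditions: LiN(SiMe3)2 (2.2 equiv), Me3SiCl (excess), THF, −78 → 0 °C; filtration under argon, used crude
Reagents that add atoms: chlorotrimethylsilane, C[Si](C)(C)Cl
Why: Kinetic enolisation with in situ silyl trapping should touch only the phenol and the methyl ketone, because the second ketone has just one hindered tertiary α-hydrogen and is deactivated by the adjacent phenoxide, so the cyclohexene centres are not disturbed.

Step 11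
Reactants: 15 trimethylsilyl enol ether of the methyl ketone; 8 2,4-bis(methoxymethoxy)benzaldehyde
Product: 17 hepta-MOM-protected (2S)-flavanone, via aldol silyl ether 16 (not isolated)
Conditions: B-n-butyl-1,3,2-oxazaborolidin-5-one from N-tosyl-(R)-tryptophan (20 mol %), EtCN, −78 °C; then CsF, 18-crown-6, DMF, −40 → 25 °C; H2O work-up
Reagents that add atoms: none
Why: Proposed new method: the chiral boron Lewis acid binds the aldehyde of 8 and the enol silane of 15 attacks its Si face (Mukaiyama aldol with silyl transfer) to give 16; fluoride then strips the silyl group from the C2 oxygen, and the freed alkoxide adds to C8a of the C8a=C4a–C4=O unit and expels fluoride, which carries the chain on by desilylating the next molecule (Si–F bond formation is the driving force). The closest known reaction types are the oxazaborolidinone-catalysed Mukaiyama aldol/dihydropyranone annulation of 1-alkoxy-3-silyloxybutadienes with aldehydes, of which this is the benzo-fused case, and the fluoride-promoted SNAr etherification of silyl ethers with acyl-activated aryl fluorides. Ring C is closed as a formal [4+2] union of the C3–C4–C4a–C8a unit with the aldehyde C=O, the C–O bond arising by 6-endo-trig addition–elimination through an anionic σ-complex whose charge rests on the C4 carbonyl. C2 (S) is set by the catalyst alone in the aldol stage, the cyclohexene centres being too remote to matter, and is not touched in the closure because the C2–O bond is never broken. The step needs ring closure to outrun retro-aldol cleavage and E1cB loss of the C2 oxygen, which the ortho C4 carbonyl, the meta placement of the C5 and C7 ether oxygens (no donation to C8a), fluoride as leaving group, a crown-ether-separated cesium alkoxide and low temperature should secure. The second ketone cannot take part, since it carries no enol silane and no enolisable methyl.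

Step 12
Reactants: 17 hepta-MOM-protected (2S)-flavanone
Product: 19 CNP0256494.1 (target), via octakis(trimethylsilyl) ether 18 (not isolated)
Conditions: Me3SiOTf, 2,2'-bipyridyl, CH2Cl2, 0 → 25 °C; then H2O, 25 °C
Reagents that add atoms: trimethylsilyl trifluoromethanesulfonate, C[Si](C)(C)OS(=O)(=O)C(F)(F)F (its silicon is carried only by intermediate 18)
Why: Silyl triflate/2,2'-bipyridyl exchange of aromatic MOM ethers to aryl silyl ethers, followed by neutral hydrolysis, avoids protic acid, so ketalisation of the ketone by flanking phenols, prenyl–phenol cyclisation and opening of the flavanone at C2 should not occur and no stereocentre is touched.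

**Compound list**
1 | 5-fluororesorcinol (5-fluorobenzene-1,3-diol) | Oc1cc(O)cc(F)c1 | starting material
2 | 1-(2-fluoro-4,6-dihydroxyphenyl)ethan-1-one | CC(=O)c1c(O)cc(O)cc1F | intermediate
3 | 1-(6-fluoro-2,4-dihydroxy-3-iodophenyl)ethan-1-one | CC(=O)c1c(O)c(I)c(O)cc1F | intermediate
4 | 1-[6-fluoro-3-iodo-2,4-bis(methoxymethoxy)phenyl]ethan-1-one | CC(=O)c1c(OCOC)c(I)c(OCOC)cc1F | intermediate
5 | myrcene (7-methyl-3-methylideneocta-1,6-diene) | C=CC(=C)CCC=C(C)C | starting material
6 | 1-[6-fluoro-2,4-bis(methoxymethoxy)-3-[(1E)-7-methyl-3-methylideneocta-1,6-dien-1-yl]phenyl]ethan-1-one | CC(=O)c1c(OCOC)c(/C=C/C(=C)CCC=C(C)C)c(OCOC)cc1F | intermediate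
7 | 2,4-dihydroxybenzaldehyde | O=Cc1ccc(O)cc1O | starting material
8 | 2,4-bis(methoxymethoxy)benzaldehyde | COCOc1ccc(C=O)c(OCOC)c1 | intermediate
9 | 1-(2,4-dihydroxyphenyl)ethan-1-one | CC(=O)c1ccc(O)cc1O | starting material
10 | prenyl bromide (1-bromo-3-methylbut-2-ene) | CC(C)=CCBr | starting material
11 | 1-[2,4-dihydroxy-3-(3-methylbut-2-en-1-yl)phenyl]ethan-1-one | CC(=O)c1ccc(O)c(CC=C(C)C)c1O | intermediate
12 | 1-[2-hydroxy-4-(methoxymethoxy)-3-(3-methylbut-2-en-1-yl)phenyl]ethan-1-one | CC(=O)c1ccc(OCOC)c(CC=C(C)C)c1O | intermediate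
13 | (2E)-3-[2,4-bis(methoxymethoxy)phenyl]-1-[2-hydroxy-4-(methoxymethoxy)-3-(3-methylbut-2-en-1-yl)phenyl]prop-2-en-1-one | COCOc1ccc(/C=C/C(=O)c2ccc(OCOC)c(CC=C(C)C)c2O)c(OCOC)c1 | intermediate
14 | 1-{3-[(1R,5S,6R)-5-[2,4-bis(methoxymethoxy)phenyl]-6-[2-hydroxy-4-(methoxymethoxy)-3-(3-methylbut-2-en-1-yl)benzoyl]-3-(4-methylpent-3-en-1-yl)cyclohex-2-en-1-yl]-6-fluoro-2,4-bis(methoxymethoxy)phenyl}ethan-1-one | CC(C)=CCCC1=C[C@@H](c2c(OCOC)cc(F)c(C(C)=O)c2OCOC)[C@H](C(=O)c2ccc(OCOC)c(CC=C(C)C)c2O)[C@@H](c2ccc(OCOC)cc2OCOC)C1 | intermediate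
15 | compound 14 with the acetyl group as its trimethylsilyl enol ether and the benzoyl 2-OH as trimethylsilyl ether | CC(C)=CCCC1=C[C@@H](c2c(OCOC)cc(F)c(C(=C)O[Si](C)(C)C)c2OCOC)[C@H](C(=O)c2ccc(OCOC)c(CC=C(C)C)c2O[Si](C)(C)C)[C@@H](c2ccc(OCOC)cc2OCOC)C1 | intermediate
16 | (S)-configured aldol silyl ether: the ring-A acyl group is C(=O)CH2CH(OSiMe3)[2,4-bis(methoxymethoxy)phenyl], fluorine still at C8a, benzoyl 2-OSiMe3 | CC(C)=CCCC1=C[C@@H](c2c(OCOC)cc(F)c(C(=O)C[C@@H](c3ccc(OCOC)cc3OCOC)O[Si](C)(C)C)c2OCOC)[C@H](C(=O)c2ccc(OCOC)c(CC=C(C)C)c2O[Si](C)(C)C)[C@@H](c2ccc(OCOC)cc2OCOC)C1 | intermediate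
17 | (2S)-2-[2,4-bis(methoxymethoxy)phenyl]-6-{(1R,5S,6R)-5-[2,4-bis(methoxymethoxy)phenyl]-6-[2-hydroxy-4-(methoxymethoxy)-3-(3-methylbut-2-en-1-yl)benzoyl]-3-(4-methylpent-3-en-1-yl)cyclohex-2-en-1-yl}-5,7-bis(methoxymethoxy)-2,3-dihydro-4H-chromen-4-one | CC(C)=CCCC1=C[C@@H](c2c(OCOC)cc3c(c2OCOC)C(=O)C[C@@H](c2ccc(OCOC)cc2OCOC)O3)[C@H](C(=O)c2ccc(OCOC)c(CC=C(C)C)c2O)[C@@H](c2ccc(OCOC)cc2OCOC)C1 | intermediate
18 | octakis(trimethylsilyl) ether of 19 (all eight phenols silylated) | CC(C)=CCCC1=C[C@@H](c2c(O[Si](C)(C)C)cc3c(c2O[Si](C)(C)C)C(=O)C[C@@H](c2ccc(O[Si](C)(C)C)cc2O[Si](C)(C)C)O3)[C@H](C(=O)c2ccc(O[Si](C)(C)C)c(CC=C(C)C)c2O[Si](C)(C)C)[C@@H](c2ccc(O[Si](C)(C)C)cc2O[Si](C)(C)C)C1 | intermediate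
19 | CNP0256494.1: (2S)-2-(2,4-dihydroxyphenyl)-6-{(1R,5S,6R)-5-(2,4-dihydroxyphenyl)-6-[2,4-dihydroxy-3-(3-methylbut-2-en-1-yl)benzoyl]-3-(4-methylpent-3-en-1-yl)cyclohex-2-en-1-yl}-5,7-dihydroxy-2,3-dihydro-4H-chromen-4-one | CC(C)=CCCC1=C[C@@H](c2c(O)cc3c(c2O)C(=O)C[C@@H](c2ccc(O)cc2O)O3)[C@H](C(=O)c2ccc(O)c(CC=C(C)C)c2O)[C@@H](c2ccc(O)cc2O)C1 | target

**Step count**
Total: 12 steps. Longest linear sequence: 8 steps (1 → 2 → 3 → 4 → 6 → 14 → 15 → 17 → 19).

**Steps most likely to fail**

1. Step 11 (the proposed new method). Retro-aldol cleavage or E1cB loss of the C2 oxygen may outrun the SNAr closure, and the aldol stage may give insufficient facial selectivity at C2. The fallback uses known chemistry and sets out from 14. The activated fluoride is displaced with the sodium alkoxide of 2-(methylsulfonyl)ethanol (NaH, DMF), whose ether eliminates methyl vinyl sulfone to give the C8a phenol F1. Claisen–Schmidt condensation of the 2'-hydroxyacetophenone F1 with 8 (KOH, EtOH) gives the 2'-hydroxychalcone F2. Enantioselective intramolecular oxa-Michael addition of the chalcone F2 under a quinine- or quinidine-derived bifunctional thiourea, whichever leads to the (2S)-flavanone, closes ring C through the O1–C2 bond. The C2 epimers are diastereomers here, so the minor one is removed by chromatography, and the route is rejoined at 17.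

2. Step 9. Exo/endo discrimination or facial selectivity may be poor, or the cycloaddition with the di-ortho-substituted aryl diene may be slow. The fallback sets out from 13 and 6. The cycloaddition is run under silica-supported zerovalent silver nanoparticles (Ag on SiO2, CH2Cl2, 50 °C), an electron-transfer-type catalysis of 2'-hydroxychalcone Diels–Alder reactions, which gives racemic material. After removal of the endo isomer, 14 is separated from its enantiomer, the (1S,5R,6S) adduct F3, on a chiral stationary phase, and the route is rejoined at 14.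

3. Step 4. Insertion of the hindered arylpalladium may be slow, the π-allylpalladium intermediate may be captured or isomerised, or myrcene may oligomerise. The fallback sets out from 4 and replaces the Heck reaction by a Suzuki–Miyaura coupling. Commercial 6-methylhept-5-en-2-one is converted (LiN(i-Pr)2, PhNTf2, THF, −78 °C) into the kinetic enol triflate, 6-methylhepta-1,5-dien-2-yl triflate F4. Coupling with ethynylmagnesium bromide under Pd(PPh3)4 gives the enyne 7-methyl-3-methylideneoct-6-en-1-yne F5. Hydroboration with pinacolborane and catalytic Cp2Zr(H)Cl gives the (E)-dienyl pinacol boronate F6. Coupling of the boronate F6 with 4 (PdCl2(dppf), K3PO4, dioxane–H2O, 80 °C) rejoins the route at 6.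

**Further compounds**
F1 | step 11 | 1-{3-[(1R,5S,6R)-5-[2,4-bis(methoxymethoxy)phenyl]-6-[2-hydroxy-4-(methoxymethoxy)-3-(3-methylbut-2-en-1-yl)benzoyl]-3-(4-methylpent-3-en-1-yl)cyclohex-2-en-1-yl]-6-hydroxy-2,4-bis(methoxymethoxy)phenyl}ethan-1-one | CC(C)=CCCC1=C[C@@H](c2c(OCOC)cc(O)c(C(C)=O)c2OCOC)[C@H](C(=O)c2ccc(OCOC)c(CC=C(C)C)c2O)[C@@H](c2ccc(OCOC)cc2OCOC)C1
F2 | step 11 | 2'-hydroxychalcone from F1 and 8 (ring-A acyl group is (E)-C(=O)CH=CH[2,4-bis(methoxymethoxy)phenyl]) | CC(C)=CCCC1=C[C@@H](c2c(OCOC)cc(O)c(C(=O)/C=C/c3ccc(OCOC)cc3OCOC)c2OCOC)[C@H](C(=O)c2ccc(OCOC)c(CC=C(C)C)c2O)[C@@H](c2ccc(OCOC)cc2OCOC)C1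
F3 | step 9 | enantiomer of 14, the (1S,5R,6S) adduct | CC(C)=CCCC1=C[C@H](c2c(OCOC)cc(F)c(C(C)=O)c2OCOC)[C@@H](C(=O)c2ccc(OCOC)c(CC=C(C)C)c2O)[C@H](c2ccc(OCOC)cc2OCOC)C1
F4 | step 4 | 6-methylhepta-1,5-dien-2-yl trifluoromethanesulfonate | C=C(CCC=C(C)C)OS(=O)(=O)C(F)(F)F
F5 | step 4 | 7-methyl-3-methylideneoct-6-en-1-yne | C#CC(=C)CCC=C(C)C
F6 | step 4 | 4,4,5,5-tetramethyl-2-[(1E)-7-methyl-3-methylideneocta-1,6-dien-1-yl]-1,3,2-dioxaborolane | CC(C)=CCCC(=C)/C=C/B1OC(C)(C)C(C)(C)O1
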